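**Retrosynthetic overview**
1. Ring B is bought as (−)-menthone 1; regioselective dehydrogenation gives (S)-piperitone 4, which carries the C7 stereocentre.
2. Disconnection of C10–C1 and C5–C4: enone–alkene [2+2] photocycloaddition of 4 with 1-methylcyclobutene 5 gives tricyclic ketone 6.
3. Disconnection of C1–Br and C4–OH: strain-release bromohydroxylation of the C1–C4 σ bond of 6 unveils ring A (7); C5 is then epimerised to the trans-decalin 8.
4. Endgame: hydroxyl-directed reduction at C6 (diol 11), then selective 6-O-acetylation (target 12).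
5. Ring order: ring B (bought), two fused cyclobutanes (light), ring A (σ-bond opening).

Assumption: 1-methylcyclobutene 5 is bought from a specialty supplier, and a one-pot operation counts as one step; eudesmane numbering (C1–C15) is used throughout.

**Step 1**
Reactants: 1 (−)-menthone
Product: 4 (S)-(+)-piperitone, via lithium enolate 2 (not isolated), via alpha-sulfilimine ketone 3 (not isolated)
Conditions: LiN(iPr)2 (1.05 equiv), THF, −78 °C; then PhS(Cl)=NtBu (1.1 equiv), −78 °C
Reagents that add atoms: none
Why: Kinetic deprotonation at −78 °C takes place at the CH2 flank, so the isopropyl-bearing centre is never enolised; S-sulfinimidoylation of the enolate and syn-elimination across C5–C6 (Mukaiyama one-pot ketone dehydrogenation) give the enone with the (S)-centre intact and no new stereocentre.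

**Step 2**
Reactants: 4 (S)-(+)-piperitone; 5 1-methylcyclobut-1-ene
Product: 6 cis-anti-cis head-to-head photoadduct (1,4-cyclo-5β-eudesman-6-one)
Conditions: hν (350 nm, Pyrex), 5 (6 equiv), CH2Cl2, −60 °C
Reagents that add atoms: none
Why: Enone–alkene [2+2] photocycloaddition through the triplet enone and a 1,4-biradical: first bonding of the enone β-carbon to the unsubstituted cyclobutene carbon (tertiary radical, no vicinal quaternary centres) gives the head-to-head adduct, the four-membered ring closes cis on the cyclohexanone with the cyclobutene ring anti to ring B, and approach anti to the isopropyl group sets C10 (methyl β, cis to isopropyl), the minor syn-facial and head-to-tail isomers being removed by chromatography.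

**Step 3**
Reactants: 6 cis-anti-cis photoadduct
Product: 7 1β-bromo-4β-hydroxy-5β-eudesman-6-one (cis-fused)
Conditions: N-bromosuccinimide (1.2 equiv), (CF3)2CHOH–H2O (9:1), 0 °C, dark
Reagents that add atoms: N-bromosuccinimide, O=C1CCC(=O)N1Br; water, O
Why: Proposed new method: electrophilic strain-release 1,4-bromohydroxylation of the central σ bond of a bicyclo[2.2.0]hexane, in which Br+ (N-bromosuccinimide activated by hydrogen bonding to the fluorinated alcohol) attacks the less substituted bridgehead C1 on its open rear lobe, the bent C1–C4 bond (about 50 kcal/mol of strain) breaks toward the tertiary C4, and water captures C4 also from the rear, so that both carbons invert and H1 and the C4 methyl end up α (1β-Br, 4β-OH); the closest known reactions are the double-inversion bromine opening of cyclopropanes and the halo-hydroxylation of bicyclo[1.1.0]butanes and bicyclo[2.1.0]pentanes.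

**Step 4**
Reactants: 7 cis-fused bromo ketol
Product: 8 1β-bromo-4β-hydroxy-5α-eudesman-6-one (trans-fused)
Conditions: DBU (0.3 equiv), toluene, 23 °C
Reagents that add atoms: none
Why: Thermodynamic epimerisation α to the ketone (enolisation, with reversible retro-aldol/aldol as a second channel) moves H5 to the α face, because in the cis-fused isomer either the fully substituted C4 or the isopropyl group must be axial on ring B, while C4 stays as (or funnels to) the epimer with equatorial methyl, which avoids a methyl/methyl 1,3-diaxial clash with the C10 methyl.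

**Step 5**
Reactants: 8 trans-fused bromo ketol
Product: 11 1β-bromo-5α-eudesmane-4β,6α-diol, via alkoxydiacetoxyhydridoborate 9 (not isolated), via cyclic diacetoxyborate 10 (not isolated)
Conditions: Me4NBH(OAc)3 (5 equiv), MeCN–AcOH (1:1), −30 °C to 0 °C; aq. NaHCO3
Reagents that add atoms: none
Why: Evans–Saksena hydroxyl-directed reduction: the axial 4β-hydroxyl exchanges onto boron and delivers hydride intramolecularly to the β face of C6 (syn-axial to the 4β-oxygen), a face closed to external hydride by the C10 methyl, giving the equatorial 6α-alcohol (1,3-anti diol).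

**Step 6**
Reactants: 11 bromo diol
Product: 12 1β-bromo-4β-hydroxy-5α-eudesman-6α-yl acetate (target)
Conditions: Ac2O (1.5 equiv), DMAP (0.1 equiv), pyridine, CH2Cl2, 23 °C
Reagents that add atoms: acetic anhydride, CC(=O)OC(C)=O
Why: DMAP-catalysed O-acylation (nucleophilic catalysis) is selective for the secondary equatorial 6α-hydroxyl over the hindered tertiary axial 4β-hydroxyl, and no stereocentre is touched.

**Compound list**
1 | (−)-menthone, (2S,5R)-5-methyl-2-(propan-2-yl)cyclohexan-1-one | C[C@@H]1CC[C@H](C(=O)C1)C(C)C | starting material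
2 | lithium (3R,6S)-3-methyl-6-(propan-2-yl)cyclohex-1-en-1-olate (kinetic enolate) | C[C@@H]1CC[C@H](C(O[Li])=C1)C(C)C | intermediate (not isolated)
3 | (3R,6S)-2-[N-tert-butyl-S-phenylsulfilimin-S-yl]-3-methyl-6-(propan-2-yl)cyclohexan-1-one (epimers at C2 and S) | C[C@@H]1CC[C@H](C(=O)C1S(=NC(C)(C)C)c2ccccc2)C(C)C | intermediate (not isolated)
4 | (S)-(+)-piperitone, (6S)-3-methyl-6-(propan-2-yl)cyclohex-2-en-1-one | CC1=CC(=O)[C@@H](CC1)C(C)C | intermediate
5 | 1-methylcyclobut-1-ene | CC1=CCC1 | starting material
6 | cis-anti-cis head-to-head photoadduct, 8-isopropyl-1,5-dimethyltricyclo[4.4.0.0(2,5)]decan-7-one = 1,4-cyclo-5β-eudesman-6-one (extra C1–C4 bond; H5, C10–CH3 and the C7 isopropyl group on the β face of ring B; C2–C3 bridge anti to ring B; 7S) | O=C1[C@@H]2[C@@]3(C)CC[C@H]3[C@]2(C)CC[C@H]1C(C)C | intermediate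
7 | 1β-bromo-4β-hydroxy-5β-eudesman-6-one (cis-fused; 4α-CH3, 7β-isopropyl, 10β-CH3; 1R,4S,5S,7S,10R) | O=C1[C@@H]2[C@@](C)(O)CC[C@@H](Br)[C@]2(C)CC[C@H]1C(C)C | intermediate
8 | 1β-bromo-4β-hydroxy-5α-eudesman-6-one (trans-fused; 1R,4S,5R,7S,10R) | O=C1[C@H]2[C@@](C)(O)CC[C@@H](Br)[C@]2(C)CC[C@H]1C(C)C | intermediate
9 | tetramethylammonium diacetoxy(hydrido)borate bound through the 4β-oxygen of 8 | C[N+](C)(C)C.O=C1[C@H]2[C@@](C)(O[BH-](OC(C)=O)OC(C)=O)CC[C@@H](Br)[C@]2(C)CC[C@H]1C(C)C | intermediate (not isolated)
10 | tetramethylammonium cyclic diacetoxyborate of the 4β,6α-diol | C[N+](C)(C)C.CC(=O)O[B-]1(OC(C)=O)O[C@@H]2[C@H]3[C@@](C)(O1)CC[C@@H](Br)[C@]3(C)CC[C@H]2C(C)C | intermediate (not isolated)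
11 | 1β-bromo-5α-eudesmane-4β,6α-diol (1R,4S,5S,6S,7S,10R) | O[C@@H]1[C@H]2[C@@](C)(O)CC[C@@H](Br)[C@]2(C)CC[C@H]1C(C)C | intermediate
12 | 1β-bromo-4β-hydroxy-5α-eudesman-6α-yl acetate (1R,4S,5S,6S,7S,10R) | CC(=O)O[C@@H]1[C@@H]2[C@@](C)(CC[C@H]1C(C)C)[C@H](Br)CC[C@]2(C)O | target

**Step count and risks**
Total step count: 6. Longest linear sequence: 6 (1 to 12).

The three steps most likely to fail:

Step 2 (regiochemistry and facial selectivity of the photocycloaddition; a head-to-tail adduct would put the methyl group on C1, and the anti-to-isopropyl preference is an expectation, not an established result). The fallback sets out from 4 and comes back at 6. Compound 4 is irradiated with methyl cyclobut-1-ene-1-carboxylate, an acceptor-substituted alkene for which bonding of the ester-bearing carbon to the enone α-carbon is the rule, to give the ester photoadduct F1. LiAlH4 reduces ketone and ester to the diol F2. Tosyl chloride in pyridine converts the primary hydroxyl selectively to the mono-tosylate F3. LiBHEt3 displaces the tosylate by hydride to give the C4-methyl alcohol F4. Dess–Martin periodinane oxidises F4 back to ketone 6. This fixes the regiochemistry only; the facial isomers still have to be separated.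

Step 3 (the proposed σ-bond bromohydroxylation; the β-keto group disfavours the C4 cation, and proton loss or retention at C1 would give the wrong products).

Step 4 (the free β-hydroxy ketone may dehydrate to the conjugated enone or stay ring-opened after retro-aldol cleavage instead of epimerising cleanly). The fallback sets out from 7 and comes back at 8. The tertiary hydroxyl is first silylated with Et3SiOTf and 2,6-lutidine to give the triethylsilyl ether F5, which cannot undergo retro-aldol cleavage. DBU in warm toluene then epimerises C5 to the trans-fused silyl ether F6. HF·pyridine removes the silyl group to give 8.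

**Further compounds**
F1 | step 2 | cis-anti-cis head-to-head photoadduct of 4 with methyl cyclobut-1-ene-1-carboxylate (methoxycarbonyl on C4 in place of the methyl group of 6) | O=C1[C@@H]2[C@@]3(C(=O)OC)CC[C@H]3[C@]2(C)CC[C@H]1C(C)C
F2 | step 2 | 6,15-diol from reduction of F1 (C6 epimers) | OC1[C@@H]2[C@@]3(CO)CC[C@H]3[C@]2(C)CC[C@H]1C(C)C
F3 | step 2 | 15-O-(4-methylbenzenesulfonyl) derivative of F2 | OC1[C@@H]2[C@@]3(COS(=O)(=O)c4ccc(C)cc4)CC[C@H]3[C@]2(C)CC[C@H]1C(C)C
F4 | step 2 | 1,4-cyclo-5β-eudesman-6-ol (C6 epimers) | OC1[C@@H]2[C@@]3(C)CC[C@H]3[C@]2(C)CC[C@H]1C(C)C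
F5 | step 4 | 1β-bromo-4β-(triethylsilyloxy)-5β-eudesman-6-one | O=C1[C@@H]2[C@@](C)(O[Si](CC)(CC)CC)CC[C@@H](Br)[C@]2(C)CC[C@H]1C(C)C
F6 | step 4 | 1β-bromo-4β-(triethylsilyloxy)-5α-eudesman-6-one | O=C1[C@H]2[C@@](C)(O[Si](CC)(CC)CC)CC[C@@H](Br)[C@]2(C)CC[C@H]1C(C)C
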